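Everything rests on cutting ring B at B1–B2, B3–B4 and B5–B6 into three two-carbon units. This exploits the alternation of oxygen-bearing atoms (B2, B4, B6) and carbon-bearing atoms (B1, B3, B5) in ring B, and the fact that its three oxygens differ. In one telescoped operation a ketene, a siloxyalkyne and methoxyethyne close ring B with B6 as free phenol, B2 as silyl ether, B4 as methyl ether and B5 as the only ring C–H of the molecule. The precursor is 3-arylpropanoyl chloride 16. It carries acetylated ring C and ring A with all five phenols as benzyl ethers, which withstand acid chloride formation and leave by neutral hydrogenolysis.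

Key step: step 11

Remarks
- **Labels.** Ring C is the central acetylated ring.
  - Ring A is the outer ring joined through the carbon between OCH3 and OH, with its butanoyl group between two OH groups.
  - Ring B is the outer ring joined through the carbon between two OH groups: B1 bridge carbon, B2 OH, B3 CH3, B4 OCH3, B5 butanoyl, B6 OH.
- **Abbreviation.** Ar = 3-acetyl-2,4,6-tris(benzyloxy)-5-{[2,4-bis(benzyloxy)-3-butanoyl-6-methoxy-5-methylphenyl]methyl}phenyl.
- **Protecting groups.** Benzyl ethers are preferred to acetal-type ethers for two reasons. An acetal oxygen ortho to the propanoyl chloride chain would be exposed to HCl and to ring closure onto the acyl chloride. Its final acidic removal would also endanger the methylene bridges.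
- **Assumption.** The target has no stereocentre and no stereogenic double bond, so the racemic intermediates 25, 27 and 29 are of no consequence.

Step 1
Reactants: 1 2-methylbenzene-1,3,5-triol
Product: 2 1-(2,4,6-trihydroxy-3-methylphenyl)butan-1-one
Conditions: PrCOCl, AlCl3, CH2Cl2/PhNO2, 0 → 40 °C; then ice, 1 M HCl
Reagents that add atoms: butanoyl chloride CCCC(=O)Cl
Why: Friedel–Crafts acylation of a highly activated arene whose two free positions are equivalent, with the first acyl group deactivating the ring against a second acylation.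

Step 2
Reactants: 2 1-(2,4,6-trihydroxy-3-methylphenyl)butan-1-one
Product: 3 1-(2,6-dihydroxy-4-methoxy-3-methylphenyl)butan-1-one (aspidinol)
Conditions: Me2SO4 (1.0 equiv), K2CO3 (1.05 equiv), acetone, reflux
Reagents that add atoms: dimethyl sulfate COS(=O)(=O)OC
Why: Williamson-type O-methylation with one equivalent of base and electrophile, selective because the OH para to the ketone is the most acidic one while both ortho OH groups are hindered and held by hydrogen bonding to the carbonyl group.

Step 3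
Reactants: 3 1-(2,6-dihydroxy-4-methoxy-3-methylphenyl)butan-1-one
Product: 4 1-{3-[(dimethylamino)methyl]-2,6-dihydroxy-4-methoxy-5-methylphenyl}butan-1-one
Conditions: aq. CH2O, aq. Me2NH, EtOH, 0 °C → rt
Reagents that add atoms: formaldehyde C=O; dimethylamine CNC
Why: Mannich aminomethylation at the single free ring carbon of 3, which lies between OCH3 and OH and is activated by three oxygen substituents.

Step 4
Reactants: 5 1-(2,4,6-trihydroxyphenyl)ethan-1-one
Product: 7 3-acetyl-2,4,6-trihydroxybenzaldehyde, via iminium chloride 6 (not isolated)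
Conditions: POCl3 (1.1 equiv), DMF, EtOAc, 0 °C → rt; then H2O, 50 °C
Reagents that add atoms: N,N-dimethylformamide CN(C)C=O; water O
Why: Vilsmeier–Haack formylation of an acylphloroglucinol, which stops at the monoaldehyde because one equivalent of reagent is used and iminium salt 6 is strongly deactivated.

Step 5
Reactants: 4 1-{3-[(dimethylamino)methyl]-2,6-dihydroxy-4-methoxy-5-methylphenyl}butan-1-one; 7 3-acetyl-2,4,6-trihydroxybenzaldehyde
Product: 9 3-acetyl-5-[(3-butanoyl-2,4-dihydroxy-6-methoxy-5-methylphenyl)methyl]-2,4,6-trihydroxybenzaldehyde, via o-quinone methide 8 (not isolated)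
Conditions: 1,4-dioxane, 100 °C, N2; then 1 M HCl wash
Reagents that add atoms: none
Why: Thermal loss of dimethylamine from the phenolic Mannich base gives o-quinone methide 8, and Michael-type C-alkylation by the only free ring carbon of 7 followed by rearomatization forms the A–C methylene bridge, so that neither partner can react twice.

Step 6
Reactants: 9 3-acetyl-5-[(3-butanoyl-2,4-dihydroxy-6-methoxy-5-methylphenyl)methyl]-2,4,6-trihydroxybenzaldehyde
Product: 10 pentabenzyl ether aldehyde ArCHO
Conditions: BnBr (7 equiv), K2CO3 (8 equiv), n-Bu4NI (cat.), DMF, rt → 50 °C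
Reagents that add atoms: benzyl bromide BrCc1ccccc1
Why: Williamson ether synthesis in a polar aprotic solvent, which favours O- over C-benzylation of the phenolates and also locks the base-labile methylene bridge because no free ortho phenol remains.

Step 7
Reactants: 10 pentabenzyl ether aldehyde ArCHO; 11 2,2-dimethyl-1,3-dioxane-4,6-dione (Meldrum's acid)
Product: 15 3-arylpropanoic acid ArCH2CH2CO2H, via arylidene Meldrum's acid 12 (not isolated), via arylmethyl Meldrum's acid 13 (not isolated), via arylmethylmalonic acid 14 (not isolated)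
Conditions: HCO2H/Et3N (5:2), 25 °C, then 100 °C
Reagents that add atoms: none
Why: One-pot Knoevenagel condensation, conjugate transfer hydrogenation of the alkylidene Meldrum's acid by formate, and hydrolysis with decarboxylation on heating, a known direct conversion of aromatic aldehydes into 3-arylpropanoic acids that leaves benzyl ethers and the hindered ketones untouched.

Step 8
Reactants: 15 3-arylpropanoic acid ArCH2CH2CO2H
Product: 16 3-arylpropanoyl chloride ArCH2CH2COCl
Conditions: (COCl)2 (1.5 equiv), DMF (cat.), CH2Cl2, 0 °C → rt; evaporation, toluene chase, used crude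
Reagents that add atoms: oxalyl chloride ClC(=O)C(=O)Cl
Why: Standard acid chloride formation through a catalytic chloroiminium species, safe here because benzyl ethers tolerate the HCl evolved and no ring position is free for intramolecular acylation.

Step 9
Reactants: 17 propyne
Product: 20 1-(triisopropylsilyloxy)prop-1-yne, via prop-1-ynyllithium 18 (not isolated), via lithium ynolate 19 (not isolated)
Conditions: n-BuLi, THF, −78 °C; t-BuOOLi (from t-BuOOH and LiN(SiMe3)2, THF, −78 °C), −78 → 0 °C; i-Pr3SiOTf, −78 → 0 °C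
Reagents that add atoms: tert-butyl hydroperoxide CC(C)(C)OO; triisopropylsilyl trifluoromethanesulfonate CC(C)[Si](C(C)C)(C(C)C)OS(=O)(=O)C(F)(F)F
Why: Oxidation of a lithium acetylide with lithium tert-butyl peroxide gives the ynolate, which the bulky silyl triflate traps on oxygen and not on carbon, the established route to triisopropylsiloxyalkynes.

Step 10
Reactants: 21 2-chloro-1,1-dimethoxyethane
Product: 23 methoxyethyne, via sodium methoxyacetylide 22 (not isolated)
Conditions: NaNH2 (3.1 equiv), liquid NH3, −33 °C; NH3 evaporated; cold sat. aq. NaCl, product distilled into a cold trap and kept as a cold toluene solution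
Reagents that add atoms: none
Why: Twofold base-induced elimination (methanol, then HCl) from the chloroacetal, the classical preparation of alkoxyethynes, with the third equivalent of base holding the product as its acetylide until the quench.

Step 11
Reactants: 16 3-arylpropanoyl chloride ArCH2CH2COCl; 20 1-(triisopropylsilyloxy)prop-1-yne; 23 methoxyethyne
Product: 30 2-(ArCH2)-5-methoxy-4-methyl-3-(triisopropylsilyloxy)phenol, via ketene 24 (not isolated), via siloxycyclobutenone 25 (not isolated), via vinylketene 26 (not isolated), via vinylcyclobutenone 27 (not isolated), via dienylketene 28 (not isolated), via cyclohexadienone 29 (not isolated)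
Conditions: 20 (1.3 equiv), Et3N (1.5 equiv), toluene, 25 °C, slow addition of 16; filtration under Ar, Et3N and surplus 20 removed at 0.05 mbar; then 23 (10 equiv), toluene, sealed tube, 80 → 120 °C
Reagents that add atoms: none
Why: Et3N dehydrochlorinates 16 to aldoketene 24, whose carbonyl carbon is attacked by the methyl-bearing, oxygen-free carbon of 20, so that the [2+2] cycloaddition forms B1–B2 and gives cyclobutenone 25. On heating, 25 opens in a conrotatory 4π electrocyclic reaction, the arylmethyl group turning outward, to vinylketene 26, which adds [2+2] to 23 (B5–B6 and B3–B4) to give 27. A second 4π opening gives dienylketene 28, and ring B closes by 6π electrocyclization between the ketene carbon B6 and B1, followed by tautomerization of dienone 29 to phenol 30. The closest known reaction types are the ketene–siloxyalkyne cycloaddition to 3-siloxycyclobutenones and the Danheiser benzannulation of cyclobutenones with alkoxyalkynes. No stereocentre has to be controlled, since those of 25, 27 and 29 vanish on aromatization. The step needs head-to-tail regiochemistry in both cycloadditions, which the oxygen polarization of both ynol ethers secures and which puts OCH3 para to B1, and it needs the vinylketene to meet 23 rather than 20, which removal of surplus 20 and a large excess of the unhindered terminal alkyne secure.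

Step 12
Reactants: 30 2-(ArCH2)-5-methoxy-4-methyl-3-(triisopropylsilyloxy)phenol
Product: 32 2-(ArCH2)-6-iodo-5-methoxy-4-methyl-3-(triisopropylsilyloxy)phenyl butanoate, via iodophenol 31 (not isolated)
Conditions: NIS (1.05 equiv), CH2Cl2, −20 °C, dark; then Et3N, DMAP (cat.), PrCOCl, 0 °C → rt
Reagents that add atoms: N-iodosuccinimide O=C1CCC(=O)N1I; butanoyl chloride CCCC(=O)Cl
Why: Electrophilic aromatic iodination at B5, the only ring C–H of the molecule and ortho or para to three oxygens, followed in the same flask by DMAP-catalysed esterification of the B6 phenol.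

Step 13
Reactants: 32 2-(ArCH2)-6-iodo-5-methoxy-4-methyl-3-(triisopropylsilyloxy)phenyl butanoate
Product: 34 1-[3-(ArCH2)-2-hydroxy-6-methoxy-5-methyl-4-(triisopropylsilyloxy)phenyl]butan-1-one, via aryllithium 33 (not isolated)
Conditions: n-BuLi (1.05 equiv), THF/Et2O, −100 → −78 °C; sat. aq. NH4Cl
Reagents that add atoms: none
Why: Anionic Fries rearrangement triggered by iodine–lithium exchange, in which the exchange outruns carbonyl addition at −100 °C, both ketones are shielded by two ortho benzyloxy groups each, and aryllithium 33 attacks the neighbouring ester carbonyl intramolecularly (1,3 O→C acyl shift) to place the butanoyl group on B5.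

Step 14
Reactants: 34 1-[3-(ArCH2)-2-hydroxy-6-methoxy-5-methyl-4-(triisopropylsilyloxy)phenyl]butan-1-one
Product: 35 1-[3-(ArCH2)-2,4-dihydroxy-6-methoxy-5-methylphenyl]butan-1-one
Conditions: n-Bu4NF, AcOH (1.2 equiv each), THF, 0 °C
Reagents that add atoms: none
Why: Fluoride-induced cleavage of the aryl silyl ether, buffered with acetic acid so that the ketones and the methylene bridges see no strong base.

Step 15
Reactants: 35 1-[3-(ArCH2)-2,4-dihydroxy-6-methoxy-5-methylphenyl]butan-1-one
Product: 36 CNP0184345.0 (target)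
Conditions: H2 (1 atm), Pd/C (10 wt%), EtOAc/MeOH, rt
Reagents that add atoms: none
Why: Hydrogenolysis of the five aryl benzyl ethers under neutral conditions, which spares the aryl methyl ethers, the hydrogen-bonded aryl ketones and the acid- and base-labile diarylmethane links.

Compound list
1 | 2-methylbenzene-1,3,5-triol (2-methylphloroglucinol) | Cc1c(O)cc(O)cc1O | starting material
2 | 1-(2,4,6-trihydroxy-3-methylphenyl)butan-1-one | CCCC(=O)c1c(O)c(C)c(O)cc1O | intermediate
3 | 1-(2,6-dihydroxy-4-methoxy-3-methylphenyl)butan-1-one (aspidinol) | CCCC(=O)c1c(O)c(C)c(OC)cc1O | intermediate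
4 | 1-{3-[(dimethylamino)methyl]-2,6-dihydroxy-4-methoxy-5-methylphenyl}butan-1-one (ring A Mannich base) | CCCC(=O)c1c(O)c(C)c(OC)c(CN(C)C)c1O | intermediate
5 | 1-(2,4,6-trihydroxyphenyl)ethan-1-one | CC(=O)c1c(O)cc(O)cc1O | starting material
6 | [(3-acetyl-2,4,6-trihydroxyphenyl)methylidene]dimethylammonium chloride (not isolated) | CC(=O)c1c(O)cc(O)c(C=[N+](C)C)c1O.[Cl-] | intermediate
7 | 3-acetyl-2,4,6-trihydroxybenzaldehyde | CC(=O)c1c(O)cc(O)c(C=O)c1O | intermediate
8 | 2-butanoyl-3-hydroxy-5-methoxy-4-methyl-6-methylidenecyclohexa-2,4-dien-1-one (ring A o-quinone methide, not isolated) | C=C1C(=O)C(C(=O)CCC)=C(O)C(C)=C1OC | intermediate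
9 | 3-acetyl-5-[(3-butanoyl-2,4-dihydroxy-6-methoxy-5-methylphenyl)methyl]-2,4,6-trihydroxybenzaldehyde | O=Cc1c(O)c(Cc2c(O)c(C(=O)CCC)c(O)c(C)c2OC)c(O)c(C(C)=O)c1O | intermediate
10 | ArCHO, pentabenzyl ether of 9 | O=Cc1c(OCc9ccccc9)c(Cc2c(OCc9ccccc9)c(C(=O)CCC)c(OCc9ccccc9)c(C)c2OC)c(OCc9ccccc9)c(C(C)=O)c1OCc9ccccc9 | intermediate
11 | 2,2-dimethyl-1,3-dioxane-4,6-dione (Meldrum's acid) | CC1(C)OC(=O)CC(=O)O1 | starting material
12 | 5-(Ar-methylidene)-2,2-dimethyl-1,3-dioxane-4,6-dione (not isolated) | CC3(C)OC(=O)C(=Cc1c(OCc9ccccc9)c(Cc2c(OCc9ccccc9)c(C(=O)CCC)c(OCc9ccccc9)c(C)c2OC)c(OCc9ccccc9)c(C(C)=O)c1OCc9ccccc9)C(=O)O3 | intermediate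
13 | 5-(ArCH2)-2,2-dimethyl-1,3-dioxane-4,6-dione (not isolated) | CC3(C)OC(=O)C(Cc1c(OCc9ccccc9)c(Cc2c(OCc9ccccc9)c(C(=O)CCC)c(OCc9ccccc9)c(C)c2OC)c(OCc9ccccc9)c(C(C)=O)c1OCc9ccccc9)C(=O)O3 | intermediate
14 | 2-(ArCH2)propanedioic acid (not isolated) | OC(=O)C(Cc1c(OCc9ccccc9)c(Cc2c(OCc9ccccc9)c(C(=O)CCC)c(OCc9ccccc9)c(C)c2OC)c(OCc9ccccc9)c(C(C)=O)c1OCc9ccccc9)C(=O)O | intermediate
15 | 3-Ar-propanoic acid | OC(=O)CCc1c(OCc9ccccc9)c(Cc2c(OCc9ccccc9)c(C(=O)CCC)c(OCc9ccccc9)c(C)c2OC)c(OCc9ccccc9)c(C(C)=O)c1OCc9ccccc9 | intermediate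
16 | 3-Ar-propanoyl chloride (precursor of the key step) | ClC(=O)CCc1c(OCc9ccccc9)c(Cc2c(OCc9ccccc9)c(C(=O)CCC)c(OCc9ccccc9)c(C)c2OC)c(OCc9ccccc9)c(C(C)=O)c1OCc9ccccc9 | intermediate
17 | propyne | CC#C | starting material
18 | prop-1-ynyllithium (not isolated) | CC#C[Li] | intermediate
19 | lithium prop-1-yn-1-olate (not isolated) | CC#C[O-].[Li+] | intermediate
20 | 1-(triisopropylsilyloxy)prop-1-yne | CC#CO[Si](C(C)C)(C(C)C)C(C)C | intermediate
21 | 2-chloro-1,1-dimethoxyethane (chloroacetaldehyde dimethyl acetal) | COC(CCl)OC | starting material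
22 | sodium methoxyacetylide (not isolated) | COC#[C-].[Na+] | intermediate
23 | methoxyethyne | COC#C | intermediate
24 | 3-Ar-prop-1-en-1-one, ArCH2CH=C=O (not isolated) | O=C=CCc1c(OCc9ccccc9)c(Cc2c(OCc9ccccc9)c(C(=O)CCC)c(OCc9ccccc9)c(C)c2OC)c(OCc9ccccc9)c(C(C)=O)c1OCc9ccccc9 | intermediate
25 | 4-(ArCH2)-2-methyl-3-(triisopropylsilyloxy)cyclobut-2-en-1-one, racemic (not isolated) | O=C3C(C)=C(O[Si](C(C)C)(C(C)C)C(C)C)C3Cc1c(OCc9ccccc9)c(Cc2c(OCc9ccccc9)c(C(=O)CCC)c(OCc9ccccc9)c(C)c2OC)c(OCc9ccccc9)c(C(C)=O)c1OCc9ccccc9 | intermediate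
26 | (Z)-5-Ar-2-methyl-3-(triisopropylsilyloxy)penta-1,3-dien-1-one (not isolated) | O=C=C(C)/C(O[Si](C(C)C)(C(C)C)C(C)C)=C/Cc1c(OCc9ccccc9)c(Cc2c(OCc9ccccc9)c(C(=O)CCC)c(OCc9ccccc9)c(C)c2OC)c(OCc9ccccc9)c(C(C)=O)c1OCc9ccccc9 | intermediate
27 | 4-[(Z)-3-Ar-1-(triisopropylsilyloxy)prop-1-enyl]-3-methoxy-4-methylcyclobut-2-en-1-one, racemic (not isolated) | O=C3C=C(OC)C3(C)/C(O[Si](C(C)C)(C(C)C)C(C)C)=C/Cc1c(OCc9ccccc9)c(Cc2c(OCc9ccccc9)c(C(=O)CCC)c(OCc9ccccc9)c(C)c2OC)c(OCc9ccccc9)c(C(C)=O)c1OCc9ccccc9 | intermediate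
28 | (3E,5Z)-7-Ar-3-methoxy-4-methyl-5-(triisopropylsilyloxy)hepta-1,3,5-trien-1-one (not isolated) | O=C=C/C(OC)=C(C)\C(O[Si](C(C)C)(C(C)C)C(C)C)=C\Cc1c(OCc9ccccc9)c(Cc2c(OCc9ccccc9)c(C(=O)CCC)c(OCc9ccccc9)c(C)c2OC)c(OCc9ccccc9)c(C(C)=O)c1OCc9ccccc9 | intermediate
29 | 6-(ArCH2)-3-methoxy-4-methyl-5-(triisopropylsilyloxy)cyclohexa-2,4-dien-1-one, racemic (not isolated) | O=C3C=C(OC)C(C)=C(O[Si](C(C)C)(C(C)C)C(C)C)C3Cc1c(OCc9ccccc9)c(Cc2c(OCc9ccccc9)c(C(=O)CCC)c(OCc9ccccc9)c(C)c2OC)c(OCc9ccccc9)c(C(C)=O)c1OCc9ccccc9 | intermediate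
30 | 2-(ArCH2)-5-methoxy-4-methyl-3-(triisopropylsilyloxy)phenol (product of the key step: B6 OH, B5 H, B4 OCH3, B3 CH3, B2 OSi(i-Pr)3) | Oc3cc(OC)c(C)c(O[Si](C(C)C)(C(C)C)C(C)C)c3Cc1c(OCc9ccccc9)c(Cc2c(OCc9ccccc9)c(C(=O)CCC)c(OCc9ccccc9)c(C)c2OC)c(OCc9ccccc9)c(C(C)=O)c1OCc9ccccc9 | intermediate
31 | 2-(ArCH2)-6-iodo-5-methoxy-4-methyl-3-(triisopropylsilyloxy)phenol (not isolated) | Oc3c(I)c(OC)c(C)c(O[Si](C(C)C)(C(C)C)C(C)C)c3Cc1c(OCc9ccccc9)c(Cc2c(OCc9ccccc9)c(C(=O)CCC)c(OCc9ccccc9)c(C)c2OC)c(OCc9ccccc9)c(C(C)=O)c1OCc9ccccc9 | intermediate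
32 | 2-(ArCH2)-6-iodo-5-methoxy-4-methyl-3-(triisopropylsilyloxy)phenyl butanoate | CCCC(=O)Oc3c(I)c(OC)c(C)c(O[Si](C(C)C)(C(C)C)C(C)C)c3Cc1c(OCc9ccccc9)c(Cc2c(OCc9ccccc9)c(C(=O)CCC)c(OCc9ccccc9)c(C)c2OC)c(OCc9ccccc9)c(C(C)=O)c1OCc9ccccc9 | intermediate
33 | B5 aryllithium derived from 32 (not isolated) | CCCC(=O)Oc3c([Li])c(OC)c(C)c(O[Si](C(C)C)(C(C)C)C(C)C)c3Cc1c(OCc9ccccc9)c(Cc2c(OCc9ccccc9)c(C(=O)CCC)c(OCc9ccccc9)c(C)c2OC)c(OCc9ccccc9)c(C(C)=O)c1OCc9ccccc9 | intermediate
34 | 1-[3-(ArCH2)-2-hydroxy-6-methoxy-5-methyl-4-(triisopropylsilyloxy)phenyl]butan-1-one | Oc3c(C(=O)CCC)c(OC)c(C)c(O[Si](C(C)C)(C(C)C)C(C)C)c3Cc1c(OCc9ccccc9)c(Cc2c(OCc9ccccc9)c(C(=O)CCC)c(OCc9ccccc9)c(C)c2OC)c(OCc9ccccc9)c(C(C)=O)c1OCc9ccccc9 | intermediate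
35 | 1-[3-(ArCH2)-2,4-dihydroxy-6-methoxy-5-methylphenyl]butan-1-one | Oc3c(C(=O)CCC)c(OC)c(C)c(O)c3Cc1c(OCc9ccccc9)c(Cc2c(OCc9ccccc9)c(C(=O)CCC)c(OCc9ccccc9)c(C)c2OC)c(OCc9ccccc9)c(C(C)=O)c1OCc9ccccc9 | intermediate
36 | CNP0184345.0 | CCCC(=O)c1c(O)c(C)c(OC)c(Cc2c(O)c(Cc3c(O)c(C)c(OC)c(C(=O)CCC)c3O)c(O)c(C(C)=O)c2O)c1O | target

Total step count: 15 (steps 4, 9 and 10 are side branches).
Longest linear sequence: 12 steps (1, 2, 3, 5, 6, 7, 8, 11, 12, 13, 14, 15).

Steps most likely to fail

**1. Step 11 (key step).**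
- What may go wrong:
  - the monosubstituted ketene dimerizes before it meets the siloxyalkyne;
  - the donor-stabilised cyclobutenone is reluctant to undergo 4π opening;
  - the newly formed phenol is acylated by vinylketene that has not yet reacted;
  - methoxyethyne polymerizes on heating.
- Fallback: ring B is brought in preformed and the second bridge is made by o-quinone methide coupling. It sets out from 2, 4 and 5 and comes back at 36.
  - Heating 4 with an excess of 5 in dioxane should give 1-{3-[(3-acetyl-2,4,6-trihydroxyphenyl)methyl]-2,6-dihydroxy-4-methoxy-5-methylphenyl}butan-1-one F1.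
  - CH2O and Me2NH in EtOH should aminomethylate its last ring C position to the ring C Mannich base of the A–C dimer F2.
  - Separately, MOMCl and i-Pr2NEt should protect in 2 the two phenols not held in the hydrogen bond beside the methyl group, giving 1-[2-hydroxy-4,6-bis(methoxymethoxy)-3-methylphenyl]butan-1-one F3.
  - MeI and K2CO3 should methylate the remaining phenol to 1-[2-methoxy-4,6-bis(methoxymethoxy)-3-methylphenyl]butan-1-one F4.
  - HCl in MeOH should release 1-(4,6-dihydroxy-2-methoxy-3-methylphenyl)butan-1-one F5.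
  - Heating F2 with F5 in dioxane should join the ring carbon between the two OH groups of F5 to the methylene unit and give 36 directly.

**2. Step 13.**
- What may go wrong:
  - proton transfer from the α-positions of the ketones or the ester quenches the aryllithium, with net loss of iodine;
  - butyllithium adds to the ester carbonyl;
  - the ester enolizes and ketene is lost.
- Fallback: electrophilic instead of anionic acylation. It sets out from 30 and comes back at 36.
  - CsF, BnBr and K2CO3 in DMF should exchange the silyl group and cap the free phenol in one operation. This gives the heptabenzyl ether with B5–H F6.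
  - Butanoic acid and (CF3CO)2O in CH2Cl2 at 0 °C (mixed-anhydride Friedel–Crafts acylation) should acylate B5. B5 is the only ring C–H and sits on the only ring without an acyl group. The product is the heptabenzyl ether of the target F7.
  - H2 over Pd/C then gives 36.

**3. Step 5.**
- What may go wrong:
  - the doubly acylated ring C is a sluggish carbon nucleophile;
  - the methylene unit is exchanged by retro-Mannich and retro-Michael processes, leading to symmetrical coupling;
  - the liberated amine reversibly ties up the aldehyde.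
- Fallback: the electrophile and nucleophile roles are reversed. It sets out from 7 and 3 and comes back at 9.
  - CH2O and Me2NH should convert 7 into 3-acetyl-5-[(dimethylamino)methyl]-2,4,6-trihydroxybenzaldehyde F8.
  - Its more electrophilic o-quinone methide, generated in hot dioxane, should be captured by the single free carbon of the more nucleophilic monoacylated 3 to give 9.

Further compounds
F1 | step 11 | 1-{3-[(3-acetyl-2,4,6-trihydroxyphenyl)methyl]-2,6-dihydroxy-4-methoxy-5-methylphenyl}butan-1-one | CCCC(=O)c1c(O)c(C)c(OC)c(Cc2c(O)cc(O)c(C(C)=O)c2O)c1O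
F2 | step 11 | ring C Mannich base of the A–C dimer, 1-{3-({3-acetyl-5-[(dimethylamino)methyl]-2,4,6-trihydroxyphenyl}methyl)-2,6-dihydroxy-4-methoxy-5-methylphenyl}butan-1-one | CCCC(=O)c1c(O)c(C)c(OC)c(Cc2c(O)c(CN(C)C)c(O)c(C(C)=O)c2O)c1O
F3 | step 11 | 1-[2-hydroxy-4,6-bis(methoxymethoxy)-3-methylphenyl]butan-1-one | CCCC(=O)c1c(O)c(C)c(OCOC)cc1OCOC
F4 | step 11 | 1-[2-methoxy-4,6-bis(methoxymethoxy)-3-methylphenyl]butan-1-one | CCCC(=O)c1c(OC)c(C)c(OCOC)cc1OCOC
F5 | step 11 | 1-(4,6-dihydroxy-2-methoxy-3-methylphenyl)butan-1-one | CCCC(=O)c1c(OC)c(C)c(O)cc1O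
F6 | step 13 | heptabenzyl ether with B5–H (B2 and B6 benzyl ethers of desilylated 30) | COc3cc(OCc9ccccc9)c(Cc1c(OCc9ccccc9)c(Cc2c(OCc9ccccc9)c(C(=O)CCC)c(OCc9ccccc9)c(C)c2OC)c(OCc9ccccc9)c(C(C)=O)c1OCc9ccccc9)c(OCc9ccccc9)c3C
F7 | step 13 | heptabenzyl ether of the target | COc3c(C(=O)CCC)c(OCc9ccccc9)c(Cc1c(OCc9ccccc9)c(Cc2c(OCc9ccccc9)c(C(=O)CCC)c(OCc9ccccc9)c(C)c2OC)c(OCc9ccccc9)c(C(C)=O)c1OCc9ccccc9)c(OCc9ccccc9)c3C
F8 | step 5 | 3-acetyl-5-[(dimethylamino)methyl]-2,4,6-trihydroxybenzaldehyde | CC(=O)c1c(O)c(C=O)c(O)c(CN(C)C)c1O
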